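**Retrosynthetic overview**
- Feature (labdane numbering): the axial methyl C20 on quaternary C10 and the first chain carbon C11 on C9 are neighbours on ring B. They lie on the same face and flank the oxygenated C8, so together they are one acetylene unit laid across C9=C10 of a C8 enone.
- Late disconnections: the C17 aldehyde comes from an 8,17-diol kept as an acetonide. C12–C13 comes from hydroboration and B-alkyl Suzuki coupling of a C9 vinyl group with methyl (Z)-3-iodobut-2-enoate.
- Middle disconnections: the vinyl and methyl groups come from a C11/C20 dialdehyde, made by ozonolysis of a C11=C20 cyclobutene. C8–C17 comes from equatorial addition of a hydroxymethyl-anion equivalent to the C8 ketone.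
- Key disconnection: the cyclobutene comes from a [2+2] photocycloaddition of acetylene to a 3-silyloxy-4,4-dimethyl octalone, itself made from 6-methoxy-2-tetralone.
- Ring order: rings A and B are already present in the tetralone, and ring B is dearomatised by Birch reduction. The only ring closed is the temporary cyclobutene (step 6), opened again in step 10. Stereochemical relay: C3, then C5, then C10/C9, then C8.

Key step: step 6

Remark on the chemistry: labdane numbering is used for all bicyclic compounds; the SMILES is read as the ent-labdane (3R,5S,8R,9S,10R,13Z), with 3-OH equatorial, C20 axial, H5 and H9 on the opposite face, 8-OH axial on the C20 face and the C17 aldehyde equatorial.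

**Step 1**
Reactants: 1 6-methoxy-2-tetralone; 2 iodomethane
Product: 3 6-methoxy-1,1-dimethyl-3,4-dihydronaphthalen-2(1H)-one
Conditions: KOt-Bu (2.3 equiv), MeI (2.6 equiv), THF/t-BuOH, 0 → 23 °C, N2
Reagents that add atoms: iodomethane 2, CI
Why: Enolate C-alkylation, in which the benzylic C1–H bonds of a 2-tetralone are the most acidic, so both methyl groups should enter at C1 (future C4) before C3 reacts, and no stereocenter is formed.

**Step 2**
Reactants: 3 6-methoxy-1,1-dimethyl-3,4-dihydronaphthalen-2(1H)-one
Product: 4 (2R)-6-methoxy-1,1-dimethyl-1,2,3,4-tetrahydronaphthalen-2-ol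
Conditions: (S)-2-methyl-CBS-oxazaborolidine [(S)-1-methyl-3,3-diphenyltetrahydro-1H,3H-pyrrolo[1,2-c][1,3,2]oxazaborole] (10 mol %), BH3·SMe2, THF, −20 °C; aq. work-up
Reagents that add atoms: none
Why: Corey–Bakshi–Shibata reduction, in which the ketone lies between a quaternary benzylic carbon (large) and a CH2 group (small), a pinacolone-like contrast, so the (S)-catalyst should deliver hydride to the face that gives the (R)-carbinol, which is C3 of the target.

**Step 3**
Reactants: 4 (2R)-6-methoxy-1,1-dimethyl-1,2,3,4-tetrahydronaphthalen-2-ol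
Product: 5 (2R)-6-methoxy-1,1-dimethyl-1,2,3,4,5,8-hexahydronaphthalen-2-ol
Conditions: Li, NH3(l), THF, t-BuOH, −78 → −33 °C; solid NH4Cl
Reagents that add atoms: none
Why: Birch reduction, which protonates the anisole ring at its two unsubstituted para-related positions (future C6 and C9) and leaves the C7=C8 enol ether and the tetrasubstituted C5=C10 alkene, while the lithium alkoxide at C3 is inert.

**Step 4**
Reactants: 5 (2R)-6-methoxy-1,1-dimethyl-1,2,3,4,5,8-hexahydronaphthalen-2-ol
Product: 7 (4aS,6R)-6-hydroxy-5,5-dimethyl-4,4a,5,6,7,8-hexahydronaphthalen-2(3H)-one, via deconjugated C5=C10 enone 6 (not isolated)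
Conditions: 2 M aq. HCl, THF, 23 → 45 °C; chromatography, any minor C5 epimer resubmitted to the same acid
Reagents that add atoms: water, O
Why: Enol-ether hydrolysis followed by acid-catalysed isomerisation through the C8 dienol, in which only C9 links the ketone to the C5=C10 alkene so that conjugation can give only the C9=C10 enone, and C5 is set by axial γ-protonation of the ring A half-chair that keeps the C3 hydroxyl equatorial, a reversible event whose equilibrium should favour the same isomer (H5 axial and syn to H3).

**Step 5**
Reactants: 7 (4aS,6R)-6-hydroxy-5,5-dimethyl-4,4a,5,6,7,8-hexahydronaphthalen-2(3H)-one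
Product: 8 (4aS,6R)-6-(tert-butyldimethylsilyloxy)-5,5-dimethyl-4,4a,5,6,7,8-hexahydronaphthalen-2(3H)-one (C8 enone, C9=C10 alkene)
Conditions: TBSCl, imidazole, DMAP (cat.), DMF, 50 °C
Reagents that add atoms: tert-butyldimethylsilyl chloride, CC(C)(C)[Si](C)(C)Cl
Why: Nucleophile-catalysed silylation of the equatorial neopentyl-type alcohol under essentially neutral conditions, placed after the acid step so that the silyl ether never meets aqueous HCl, and leaving the enone and the epimerisable C5 untouched.

**Step 6**
Reactants: 8 silyloxy octalone; 9 acetylene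
Product: 10 cyclobutene-fused trans-decalone (C11=C20 etheno bridge joining C9 and C10 on the face opposite H5, C8 ketone)
Conditions: acetylene (continuous stream, saturated solution), CH2Cl2, −70 °C, hν (450 W medium-pressure Hg lamp, uranium-glass filter, λ > 340 nm), stopped short of full conversion
Reagents that add atoms: acetylene 9, C#C
Why: Light above 340 nm excites only the n–π* band of 8, intersystem crossing gives the twisted π–π* triplet, its β-carbon C10 bonds to acetylene to give a triplet 1,4-diradical (α-keto radical at C9, vinyl radical at C11), and after spin inversion C9–C11 coupling completes the formal [2+2] addition. The closest known reaction type is the triplet [2+2] photocycloaddition of bicyclic cyclohexenones with acetylene, allene or dichloroethene, which gives trans-decalin-type adducts. The one ring formed, the cyclobutene C9–C10–C20=C11, is closed stepwise by radical–radical recombination of the 1,4-diradical and not by a concerted process. C10 is controlled by C5, because in the relaxed triplet C10 pyramidalises toward the chair–chair trans-decalin shape, so the new C10–C20 bond should be axial and anti to H5. C9 is controlled by C10, because a cyclobutene can span a six-membered ring only in the cis mode, which puts C11 on the C20 face and H9 syn to H5. Acetylene is symmetric, so there is no regiochemical question, and the step needs only face selectivity at C10 (secured by the H5-bearing ring fusion and opposed only by the syn-axial C4 methyl toward a slim linear partner) and protection of the β,γ-unsaturated ketone product from secondary photolysis (secured by the long-wave filter, the low temperature and partial conversion).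

**Step 7**
Reactants: 10 cyclobutene-fused trans-decalone; 11 (chloromethyl)isopropoxydimethylsilane
Product: 12 C8 tertiary alcohol bearing an equatorial CH2SiMe2(Oi-Pr) group (C17), hydroxyl axial on the C20 face
Conditions: 11, Mg, THF, reflux (Grignard formation); then 10, THF, −78 → 0 °C; aq. NH4Cl; used crude
Reagents that add atoms: (chloromethyl)isopropoxydimethylsilane 11, ClC[Si](C)(C)OC(C)C
Why: Grignard 1,2-addition of a silicon-based hydroxymethyl-anion equivalent, in which the cyclobutene with its C20 arm covers the axial face of the C8 carbonyl, so the reagent should come along the equatorial trajectory from the convex face that carries H9 and H5, placing C17 equatorial and the C8 oxygen axial (8R) as in the target.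

**Step 8**
Reactants: 12 β-hydroxysilane
Product: 13 8,17-diol (cyclobutene and C3 silyl ether retained)
Conditions: 30% aq. H2O2, KF, KHCO3, THF/MeOH (1:1), 23 °C
Reagents that add atoms: hydrogen peroxide, OO
Why: Tamao–Fleming oxidation, which turns the C17–Si bond into C17–OH by a peroxide-induced 1,2-shift from silicon to oxygen under buffered conditions in which Peterson elimination, cyclobutene epoxidation and loss of the hindered C3 silyl ether should not compete.

**Step 9**
Reactants: 13 8,17-diol
Product: 14 8,17-acetonide (spiro dioxolane at C8)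
Conditions: 2,2-dimethoxypropane, PPTS (cat.), CH2Cl2, 23 °C
Reagents that add atoms: 2,2-dimethoxypropane, COC(C)(C)OC
Why: Acid-catalysed transketalisation ties the diol into a dioxolane and so removes the axial C8 hydroxyl, which would otherwise add to the syn-axial C20 aldehyde formed in the next step.

**Step 10**
Reactants: 14 8,17-acetonide
Product: 16 C11/C20 dialdehyde acetonide (equatorial formyl on C9 plus axial formyl on C10), via secondary ozonide 15 (not isolated)
Conditions: O3, CH2Cl2, −78 °C; then PPh3, −78 → 23 °C; used without chromatography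
Reagents that add atoms: ozone, [O-][O+]=O
Why: Ozonolysis by the Criegee mechanism of the only C=C bond, which is strained and unhindered, followed by phosphine reduction of the ozonide, gives the 1,4-dialdehyde without risk to C9 because its formyl group already holds the favoured equatorial position.

**Step 11**
Reactants: 16 C11/C20 dialdehyde acetonide; 17 methyltriphenylphosphonium bromide
Product: 18 C9-vinyl C10-formyl acetonide
Conditions: 17, KN(SiMe3)2, THF, 0 °C; ylide (1.0 equiv) added slowly to 16, THF, −78 → −20 °C
Reagents that add atoms: methyltriphenylphosphonium bromide 17, C[P+](c1ccccc1)(c1ccccc1)c1ccccc1.[Br-]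
Why: Wittig methylenation with one equivalent of ylide under kinetic control, in which the C11 aldehyde sits on a tertiary carbon and is equatorial whereas the C20 aldehyde is neopentyl, axial and flanked by the syn-axial C4 methyl and C8 oxygen, so only C11 should react at a temperature where enolisation and β-elimination of the C8 oxygen are slow.

**Step 12**
Reactants: 18 C9-vinyl C10-formyl acetonide
Product: 19 C20 (E)-tosylhydrazone
Conditions: TsNHNH2 (1.05 equiv), THF, 45 °C; chromatography to remove residual hydrazide
Reagents that add atoms: 4-methylbenzenesulfonohydrazide, Cc1ccc(cc1)S(=O)(=O)NN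
Why: Hydrazone condensation of the one remaining aldehyde needs no added acid, so the acetonide, silyl ether and vinyl group persist, and removing excess hydrazide excludes later diimide reduction of the alkene.

**Step 13**
Reactants: 19 C20 (E)-tosylhydrazone
Product: 21 C9-vinyl C10-methyl acetonide, via N-boryl tosylhydrazide 20 (not isolated)
Conditions: catecholborane, CHCl3, −10 → 23 °C; then NaOAc·3H2O, reflux
Reagents that add atoms: none
Why: Caglioti-type tosylhydrazone reduction in its catecholborane variant, in which hydride goes to the C=N carbon, acetate then triggers loss of sulfinate to a monoalkyl diazene that expels N2 and leaves the C20 methyl group, while uncatalysed hydroboration of the vinyl group by catecholborane is negligible at these temperatures.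

**Step 14**
Reactants: 22 methyl but-2-ynoate
Product: 23 methyl (Z)-3-iodobut-2-enoate
Conditions: NaI, AcOH, 115 °C
Reagents that add atoms: sodium iodide, [Na+].[I-]
Why: Conjugate hydroiodination of an ynoate, in which iodide adds to C3 and the allenolate is protonated anti to it, which should give the (Z)-β-iodoenoate.

**Step 15**
Reactants: 21 C9-vinyl C10-methyl acetonide; 23 methyl (Z)-3-iodobut-2-enoate
Product: 25 methyl (13Z)-labd-13-en-15-oate with 8,17-acetonide plus 3-OTBS, via B-alkyl-9-BBN borane 24 (not isolated)
Conditions: 9-BBN dimer, THF, 0 → 23 °C; then 23, PdCl2(dppf) (5 mol %), AsPh3, Cs2CO3, DMF/H2O, 23 °C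
Reagents that add atoms: methyl (Z)-3-iodobut-2-enoate 23, COC(=O)/C=C(/C)I
Why: Hydroboration followed by B-alkyl Suzuki–Miyaura coupling, in which 9-BBN adds anti-Markovnikov to the only alkene, and oxidative addition of zerovalent palladium to the vinyl iodide, transmetalation and reductive elimination all go with retention, so the (Z) geometry of 23 becomes the 13Z geometry.

**Step 16**
Reactants: 25 coupled acetonide
Product: 26 8,17-diol with 3-OTBS and (13Z)-enoate
Conditions: AcOH/THF/H2O (3:1:1), 45 °C
Reagents that add atoms: none
Why: Mild acid hydrolysis of the dioxolane through its oxocarbenium ion leaves both C–O bonds of the diol intact, so C8 keeps its configuration, and is too weak to cleave the hindered C3 silyl ether or the methyl ester.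

**Step 17**
Reactants: 26 8,17-diol
Product: 27 8-hydroxy-17-al with 3-OTBS
Conditions: SO3·pyridine, DMSO, Et3N, CH2Cl2, 0 °C
Reagents that add atoms: none
Why: Parikh–Doering oxidation, in which only the primary C17 alcohol can give an alkoxysulfonium ylide that collapses to a carbonyl, the tertiary C8 alcohol is inert, activated DMSO does not cleave 1,2-diols, and C8 carries no hydrogen and so cannot epimerise.

**Step 18**
Reactants: 27 8-hydroxy-17-al with 3-OTBS
Product: 28 methyl (3R,5S,8R,9S,10R,13Z)-3,8-dihydroxy-17-oxolabd-13-en-15-oate (target, CNP0135080.1)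
Conditions: HF·pyridine, THF, 0 → 23 °C (polyethylene vessel)
Reagents that add atoms: none
Why: Fluoride-driven desilylation under weakly acidic conditions avoids base, which could trigger α-ketol rearrangement of the tertiary α-hydroxy aldehyde or oxa-Michael closure of the C8 hydroxyl onto the enoate.

**Compound list**
1 | 6-methoxy-2-tetralone | COc1ccc2CC(=O)CCc2c1 | starting material
2 | iodomethane | CI | starting material
3 | 6-methoxy-1,1-dimethyl-3,4-dihydronaphthalen-2(1H)-one | COc1ccc2c(c1)CCC(=O)C2(C)C | intermediate
4 | (2R)-6-methoxy-1,1-dimethyl-1,2,3,4-tetrahydronaphthalen-2-ol | COc1ccc2c(c1)CC[C@@H](O)C2(C)C | intermediate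
5 | (2R)-6-methoxy-1,1-dimethyl-1,2,3,4,5,8-hexahydronaphthalen-2-ol | COC1=CCC2=C(C1)CC[C@@H](O)C2(C)C | intermediate
6 | (6R)-6-hydroxy-5,5-dimethyl-3,4,5,6,7,8-hexahydronaphthalen-2(1H)-one (deconjugated C5=C10 enone, not isolated) | O=C1CCC2=C(C1)CC[C@@H](O)C2(C)C | intermediate
7 | (4aS,6R)-6-hydroxy-5,5-dimethyl-4,4a,5,6,7,8-hexahydronaphthalen-2(3H)-one | O=C1C=C2CC[C@@H](O)C(C)(C)[C@H]2CC1 | intermediate
8 | (4aS,6R)-6-(tert-butyldimethylsilyloxy)-5,5-dimethyl-4,4a,5,6,7,8-hexahydronaphthalen-2(3H)-one | O=C1C=C2CC[C@@H](O[Si](C)(C)C(C)(C)C)C(C)(C)[C@H]2CC1 | intermediate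
9 | acetylene | C#C | starting material
10 | cyclobutene-fused trans-decalone: C8 ketone, 3-OTBS equatorial, 4,4-dimethyl, C11=C20 bridge cis-fused at C9/C10 and anti to H5 | C3=C[C@H]1[C@]23CC[C@@H](O[Si](C)(C)C(C)(C)C)C(C)(C)[C@H]2CCC1=O | intermediate
11 | (chloromethyl)isopropoxydimethylsilane | ClC[Si](C)(C)OC(C)C | starting material
12 | adduct of 10: axial 8-OH on the C20 face, equatorial C17H2–SiMe2(Oi-Pr) | C3=C[C@H]1[C@]23CC[C@@H](O[Si](C)(C)C(C)(C)C)C(C)(C)[C@H]2CC[C@]1(O)C[Si](C)(C)OC(C)C | intermediate
13 | cyclobutene 8,17-diol (8-OH axial, CH2OH equatorial) | C3=C[C@H]1[C@]23CC[C@@H](O[Si](C)(C)C(C)(C)C)C(C)(C)[C@H]2CC[C@]1(O)CO | intermediate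
14 | cyclobutene 8,17-acetonide | C3=C[C@H]1[C@]23CC[C@@H](O[Si](C)(C)C(C)(C)C)C(C)(C)[C@H]2CC[C@]1(OC4(C)C)CO4 | intermediate
15 | secondary ozonide of 14 (1,2,4-trioxolane bridging C11 and C20, exo/endo orientation open, not isolated) | O1OC2OC1[C@H]3[C@]42CC[C@@H](O[Si](C)(C)C(C)(C)C)C(C)(C)[C@H]4CC[C@]3(OC5(C)C)CO5 | intermediate
16 | dialdehyde: C11 formyl equatorial on C9, C20 formyl axial on C10, 8,17-acetonide, 3-OTBS | O=C[C@H]1[C@]2(C=O)CC[C@@H](O[Si](C)(C)C(C)(C)C)C(C)(C)[C@H]2CC[C@]1(OC3(C)C)CO3 | intermediate
17 | methyltriphenylphosphonium bromide | C[P+](c1ccccc1)(c1ccccc1)c1ccccc1.[Br-] | starting material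
18 | C9-vinyl (C11=C12), C10-formyl (C20) acetonide | C=C[C@H]1[C@]2(C=O)CC[C@@H](O[Si](C)(C)C(C)(C)C)C(C)(C)[C@H]2CC[C@]1(OC3(C)C)CO3 | intermediate
19 | C20 (E)-tosylhydrazone of 18 | C=C[C@H]1[C@]2(/C=N/NS(=O)(=O)c3ccc(C)cc3)CC[C@@H](O[Si](C)(C)C(C)(C)C)C(C)(C)[C@H]2CC[C@]1(OC3(C)C)CO3 | intermediate
20 | N-(1,3,2-benzodioxaborol-2-yl) tosylhydrazide at C20 (not isolated) | C=C[C@H]1[C@]2(CN(B3Oc4ccccc4O3)NS(=O)(=O)c3ccc(C)cc3)CC[C@@H](O[Si](C)(C)C(C)(C)C)C(C)(C)[C@H]2CC[C@]1(OC3(C)C)CO3 | intermediate
21 | C9-vinyl, C10-methyl acetonide | C=C[C@H]1[C@]2(C)CC[C@@H](O[Si](C)(C)C(C)(C)C)C(C)(C)[C@H]2CC[C@]1(OC3(C)C)CO3 | intermediate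
22 | methyl but-2-ynoate | CC#CC(=O)OC | starting material
23 | methyl (Z)-3-iodobut-2-enoate | COC(=O)/C=C(/C)I | intermediate
24 | C12 B-alkyl-9-borabicyclo[3.3.1]nonane from 21 (not isolated) | B4(C5CCCC4CCC5)CC[C@H]1[C@]2(C)CC[C@@H](O[Si](C)(C)C(C)(C)C)C(C)(C)[C@H]2CC[C@]1(OC3(C)C)CO3 | intermediate
25 | methyl (13Z)-3-OTBS-8,17-isopropylidenedioxylabd-13-en-15-oate | COC(=O)/C=C(/C)CC[C@H]1[C@]2(C)CC[C@@H](O[Si](C)(C)C(C)(C)C)C(C)(C)[C@H]2CC[C@]1(OC3(C)C)CO3 | intermediate
26 | methyl (13Z)-3-OTBS-8,17-dihydroxylabd-13-en-15-oate | COC(=O)/C=C(/C)CC[C@H]1[C@]2(C)CC[C@@H](O[Si](C)(C)C(C)(C)C)C(C)(C)[C@H]2CC[C@]1(O)CO | intermediate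
27 | methyl (13Z)-3-OTBS-8-hydroxy-17-oxolabd-13-en-15-oate | COC(=O)/C=C(/C)CC[C@H]1[C@]2(C)CC[C@@H](O[Si](C)(C)C(C)(C)C)C(C)(C)[C@H]2CC[C@]1(O)C=O | intermediate
28 | methyl (3R,5S,8R,9S,10R,13Z)-3,8-dihydroxy-17-oxolabd-13-en-15-oate | COC(=O)/C=C(/C)CC[C@H]1[C@]2(C)CC[C@@H](O)C(C)(C)[C@H]2CC[C@]1(O)C=O | target

**Step count**
Total steps: 18. Longest linear sequence: 17 (steps 1–13 and 15–18). Step 14 is a one-step side branch.

**Steps most likely to fail**

**Step 6.** Three processes threaten this step:
- The enone triplet may be trapped inefficiently by sparingly soluble acetylene.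
- The β,γ-unsaturated ketone product may rearrange photochemically (1,3-acyl shift).
- Face selectivity at C10 may be eroded by the syn-axial C4 methyl.

The fallback sets out from 8 and returns at 10.
- Irradiation of 8 (Pyrex, CH2Cl2, −40 °C) with a large excess of (Z)-1,2-dichloroethene, a more soluble and more reactive two-carbon partner, would give the dichlorocyclobutane ketone F1. This saturated ketone is not prone to the secondary photoreaction, and its diastereomers can be separated.
- Ketalisation with 1,2-bis(trimethylsilyloxy)ethane and catalytic Me3SiOTf at −78 °C would give the dichloro ketal F2.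
- Reductive 1,2-dechlorination with sodium naphthalenide in THF at −78 °C would give the cyclobutene ketal F3.
- PPTS in wet acetone would release 10.

**Step 11.** The ylide may also attack the C20 aldehyde. It may instead act as a base on H9, which is anti-periplanar to the C8–O bond, and open the acetonide by β-elimination.

The fallback sets out from 14 and returns at 18. It keeps C20 at the alcohol level while C11 is olefinated.
- Ozonolysis of 14 in CH2Cl2/MeOH with NaBH4 work-up would give the 11,20-diol F4.
- TEMPO (cat.) with PhI(OAc)2 should oxidise the less hindered C11 carbinol first and close the γ-lactone F5, with C11 as the carbonyl.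
- i-Bu2AlH at −78 °C would give the lactol F6.
- Excess Ph3P=CH2 would open the lactol to the C9-vinyl C10-hydroxymethyl compound F7.
- Dess–Martin periodinane buffered with NaHCO3 would give 18.

**Step 13.** Hydride delivery to the crowded C20 hydrazone may be incomplete, or the diazene intermediate may decompose along other paths.

The fallback sets out from 18 and returns at 21, bypassing 19 and 20.
- NaBH4 in MeOH would give the C9-vinyl C10-hydroxymethyl compound F7.
- NaH, CS2 and then MeI would give the S-methyl xanthate F8.
- Barton–McCombie deoxygenation (Bu3SnH, AIBN, toluene, reflux) would give 21. The intermediate primary C20 radical is a 4-pentenyl radical, whose cyclisation onto the vinyl group is slow compared with hydrogen transfer from the stannane.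

**Further compounds**
F1 | step 6 | 11,20-dichloro cyclobutane-fused trans-decalone (mixture at C11 and C20) | ClC3C(Cl)[C@H]1[C@]23CC[C@@H](O[Si](C)(C)C(C)(C)C)C(C)(C)[C@H]2CCC1=O
F2 | step 6 | C8 ethylene ketal of F1 | ClC3C(Cl)[C@H]1[C@]23CC[C@@H](O[Si](C)(C)C(C)(C)C)C(C)(C)[C@H]2CCC14OCCO4
F3 | step 6 | C8 ethylene ketal of 10 | C3=C[C@H]1[C@]23CC[C@@H](O[Si](C)(C)C(C)(C)C)C(C)(C)[C@H]2CCC14OCCO4
F4 | step 11 | 11,20-diol with 8,17-acetonide and 3-OTBS | OC[C@H]1[C@]2(CO)CC[C@@H](O[Si](C)(C)C(C)(C)C)C(C)(C)[C@H]2CC[C@]1(OC3(C)C)CO3
F5 | step 11 | γ-lactone, C11 carbonyl and C20 oxymethylene | O=C3[C@H]1[C@]2(CO3)CC[C@@H](O[Si](C)(C)C(C)(C)C)C(C)(C)[C@H]2CC[C@]1(OC4(C)C)CO4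
F6 | step 11 | lactol of F5 (anomeric mixture at C11) | OC3[C@H]1[C@]2(CO3)CC[C@@H](O[Si](C)(C)C(C)(C)C)C(C)(C)[C@H]2CC[C@]1(OC4(C)C)CO4
F7 | step 11 | C9-vinyl C10-hydroxymethyl acetonide | C=C[C@H]1[C@]2(CO)CC[C@@H](O[Si](C)(C)C(C)(C)C)C(C)(C)[C@H]2CC[C@]1(OC3(C)C)CO3
F8 | step 13 | C20 O-alkyl S-methyl dithiocarbonate of F7 | C=C[C@H]1[C@]2(COC(=S)SC)CC[C@@H](O[Si](C)(C)C(C)(C)C)C(C)(C)[C@H]2CC[C@]1(OC3(C)C)CO3
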